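All runs are calculated on assumed constants; scatter was added.

Compare the north flask with the north-east run, which holds about half of its coupling partner at the same starting material, second substrate and temperature.

all flasks: starting material 0.30 M; temperature 70 °C

| charge | coupling partner | second substrate | remark | time |
|---|---|---|---|---|
| north | 1.05 equiv | 0.50 equiv | the very flask that is asked about, followed so far |  |
| north-east | 0.53 equiv | 0.50 equiv | run made earlier |  |
| flask | 1.05 equiv | 0.500 equiv |  | 15 min |

| run | time / min | target / % | starting material / % |
|---|---|---|---|
| north | 1.33 | 36 | 63 |
| north | 2.50 | 35 | 64 |
| north | 4.00 | 44 | 59 |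
| north | 5.00 | 39 | 57 |
| north | 6.00 | 42 | 61 |
| north | 8.00 | 41 | 58 |
| north | 10.0 | 44 | 59 |
| north-east | 1.33 | 19 | 82 |
| north-east | 2.00 | 17 | 80 |
| north-east | 3.00 | 24 | 79 |
| north-east | 4.00 | 23 | 81 |
| north-east | 6.00 | 23 | 80 |
| north-east | 10.0 | 22 | 76 |
| north-east | 15.0 | 24 | 78 |

(scatter of a reading: 2 percentage points)

- target that was removed still counts
- the earlier runs do not show what temperature does; that part of a forecast is a guess
- additions bring no volume worth counting

- delta: at 15 min raise the temperature by 25 K, then wait 8.0 min
- alpha: change nothing and wait 8.0 min more
- theta: at 15 min take out 90% of the target then present, then wait 8.0 min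
- gamma: at 15 min add coupling partner, 100% of the amount charged, then wait 8.0 min

* target, in percent of the starting material first charged, at 15 min
* the remedy with the largest gain of target, or "none" below 2 percentage points (delta / alpha / theta / gamma / none)
* target present, with what was taken out counted in, in percent of the starting material first charged, after alpha
* target present, with what was taken out counted in, in percent of the starting material first charged, after theta

Both flasks go flat by 4.00 min. Over their last 5 readings target averages 42.0% in the north flask and 23.2% in the north-east run, and starting material stands near the complement of each. Partner not in target is 0.630 of the starting-material charge in the north flask and 0.298 in the north-east run. So both sides of the coupling remain while target stands still, and we read each plateau as a balance.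

Taking starting material as the complement of target, the north flask reads 1.15 and the north-east run 1.01, although the north flask has twice the partner. We carry their mean 1.08 as the partner quotient: target over starting material, per unit of partner not in target, each as a fraction of the starting-material charge. It is an apparent equilibrium constant.

The wait of 8.0 min is longer than the 4.00 min the plateau took, so we expect 42.0% at 15 min and the same after alpha. Taking out 90% of the target lowers the quotient, and we reckon that restoring it brings the counted target to 58.6%. For doubling the partner we reckon 61.6%, which is more than our figure for removal, so we choose gamma. The earlier runs do not show what temperature does, so delta gets no number from us.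

The forecast gives 41%, 41% after alpha, 42% after theta and gamma as the choice, holding that “removal probably gives nothing”, and on theta it parts from our reckoning.

The flask gives 42.0%, 42.0% after alpha, 58.6% after theta and gamma as the best remedy, with a gain of 22 percentage points.

    starting material + coupling partner ⇌ target (K = 16.0 M⁻¹, k = 0.0660 M⁻¹ s⁻¹, Ea = 70.0 kJ mol⁻¹, ΔH = −68.0 kJ mol⁻¹)
    second substrate + coupling partner ⇌ second product (K = 5.70 M⁻¹, k = 0.0870 M⁻¹ s⁻¹, Ea = 72.0 kJ mol⁻¹, ΔH = 15.0 kJ mol⁻¹)
    coupling partner ⇌ dormant form (K = 2.50, k = 0.0270 s⁻¹, Ea = 92.0 kJ mol⁻¹, ΔH = −38.0 kJ mol⁻¹)
    (constants at 70 °C)

The north flask stops short mainly because of the reverse step from target to starting material and coupling partner: the run without that step reaches 82.6% against 42.0%, a difference that is 70% of what is missing. In the north flask, restoring the carried 1.08 after the removal gave us 58.6%, and the flask holds 58.6% after theta. For the neighbour charged with 2.60 equiv of coupling partner, 1.08 reckons 67.5%, and that flask holds 69.7%.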